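**Retrosynthetic overview**

1. Core locants used throughout (bicyclo[3.3.1]nonane): C1 carbinol bridgehead, C2–C3 oxirane carbons, C4 CH(OMe), C5 CH bridgehead, C6 CH(OH), C7 CH(NH-acyl), C8 CH2, C9 bridging ketone; ring A = C1-C8-C7-C6-C5-C9, ring B = C1-C2-C3-C4-C5-C9.
2. Enabling feature: C9(=O)–C1(OH) is an α-ketol (acyl anion + ketone) and C6(OH)–C7(N) a vicinal amino alcohol (nitronate + aldehyde). C9 and C6 both sit on C5 (a disguised 2-substituted malonaldehyde) and C1/C7 are 1,3-related (a 1-nitro-3-ketone), so the acyclic chain C7-C8-C1-C2=C3-C4-C5(C9)(C6) can be zipped into both rings.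
3. Key disconnection: C9–C1 (closes ring B), then C6–C7 (closes ring A), in one fluoride-triggered operation on an acyclic (Z)-enone aldehyde; C9 is carried as a 2-silyl-1,3-dithiane (masked acyl anion) and C7 as a nitromethylene.
4. After the key step: nitro to the (E)-dodec-2-enamide, C6 carbinol reset by oxidation/hydride reduction while the dithiane still masks C9, dethioacetalisation, then exo-face epoxidation of C2=C3 (oxirane formed last).
5. The acyclic precursor is assembled convergently from a 4-silyloxyhex-5-en-2-ynal and a (2-silyl-1,3-dithian-2-yl)acetaldehyde by a D-proline anti-aldol (sets C4 and C5), then O-methylation, Z-semireduction, oxidation and nitrite conjugate addition.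

Key step: step 11

Remark: the starting pentenynol is used as the racemate; its carbinol carbon becomes the C1 ketone carbon in step 9, so every intermediate before that step is a racemate or a mixture of epimers at that carbon.

**Route**

Step 1
Reactants: 1 1-penten-4-yn-3-ol (racemic)
Product: 2 tert-butyldimethyl(pent-1-en-4-yn-3-yloxy)silane (racemic)
Conditions: TBSCl, imidazole, CH2Cl2, 0 °C to rt
Reagents that add atoms: tert-butyldimethylsilyl chloride, CC(C)(C)[Si](C)(C)Cl
Why: Standard silylation of a secondary alcohol masks the carbinol that later becomes the C1 ketone carbon, and no stereocenter of the target is involved.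

Step 2
Reactants: 2 tert-butyldimethyl(pent-1-en-4-yn-3-yloxy)silane
Product: 3 4-[(tert-butyldimethylsilyl)oxy]hex-5-en-2-ynal (racemic)
Conditions: n-BuLi, THF, −78 °C; DMF; inverse quench into aq. KH2PO4
Reagents that add atoms: N,N-dimethylformamide, CN(C)C=O
Why: Formylation of a lithium acetylide with DMF is the standard route to ynals, and the buffered inverse quench should keep the liberated amine from adding to the product.

Step 3
Reactants: 4 2-(trimethylsilyl)-1,3-dithiane
Product: 5 2-[2-(trimethylsilyl)-1,3-dithian-2-yl]ethanol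
Conditions: n-BuLi, THF, −30 °C; oxirane, Et2O, −78 to −45 °C; AcOH at −78 °C
Reagents that add atoms: oxirane, C1CO1
Why: Corey–Seebach alkylation of the 2-lithio-2-silyl-dithiane with an epoxide, run cold in ether without polar additives so that the lithium alkoxide should not undergo 1,4-Brook silyl migration.

Step 4
Reactants: 5 2-[2-(trimethylsilyl)-1,3-dithian-2-yl]ethanol
Product: 6 [2-(trimethylsilyl)-1,3-dithian-2-yl]acetaldehyde
Conditions: SO3·pyridine, DMSO, i-Pr2NEt, CH2Cl2, 0 °C
Reagents that add atoms: none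
Why: Parikh–Doering oxidation should convert the primary alcohol into the aldehyde without oxidising the thioacetal sulfur atoms.

Step 5
Reactants: 3 4-[(tert-butyldimethylsilyl)oxy]hex-5-en-2-ynal, 6 [2-(trimethylsilyl)-1,3-dithian-2-yl]acetaldehyde
Product: 7 (2R,3S)-6-[(tert-butyldimethylsilyl)oxy]-3-hydroxy-2-[2-(trimethylsilyl)-1,3-dithian-2-yl]oct-7-en-4-ynal (C6 epimers)
Conditions: D-proline (20 mol%), DMF, 4 °C, slow addition of 6
Reagents that add atoms: none
Why: Proline-catalysed direct cross-aldol of two aldehydes (enamine catalysis), in which the hindered β-quaternary aldehyde 6 can only be the donor and the non-enolisable ynal 3 only the acceptor, and the hydrogen-bonded chair transition state of the D-proline enamine should give the anti (2R,3S) adduct that sets the future C4 and C5 stereocenters.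

Step 6
Reactants: 7 (2R,3S)-6-[(tert-butyldimethylsilyl)oxy]-3-hydroxy-2-[2-(trimethylsilyl)-1,3-dithian-2-yl]oct-7-en-4-ynal
Product: 8 (2R,3S)-6-[(tert-butyldimethylsilyl)oxy]-3-methoxy-2-[2-(trimethylsilyl)-1,3-dithian-2-yl]oct-7-en-4-ynal (C6 epimers)
Conditions: methyl 2,2,2-trichloroacetimidate, TfOH (cat.), CH2Cl2/cyclohexane, 0 °C to rt
Reagents that add atoms: methyl 2,2,2-trichloroacetimidate, COC(=N)C(Cl)(Cl)Cl
Why: Acid-catalysed O-alkylation with a trichloroacetimidate should methylate the β-hydroxy aldehyde without base (no retro-aldol, no alkoxide-triggered Brook shift) and without the sulfur alkylation expected from oxonium salts, leaving both stereocenters untouched.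

Step 7
Reactants: 8 (2R,3S)-6-[(tert-butyldimethylsilyl)oxy]-3-methoxy-2-[2-(trimethylsilyl)-1,3-dithian-2-yl]oct-7-en-4-ynal
Product: 9 (2R,3S)-6-hydroxy-3-methoxy-2-[2-(trimethylsilyl)-1,3-dithian-2-yl]oct-7-en-4-ynal (C6 epimers)
Conditions: HF·pyridine, THF/pyridine, 0 °C
Reagents that add atoms: none
Why: Selective O-desilylation, since acidic fluoride cleaves the O–Si bond of the TBS ether whereas the C–Si bond of the 2-silyl-dithiane needs basic, naked fluoride and should survive.

Step 8
Reactants: 9 (2R,3S)-6-hydroxy-3-methoxy-2-[2-(trimethylsilyl)-1,3-dithian-2-yl]oct-7-en-4-ynal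
Product: 10 (2R,3R,4Z)-6-hydroxy-3-methoxy-2-[2-(trimethylsilyl)-1,3-dithian-2-yl]octa-4,7-dienal (C6 epimers)
Conditions: Zn dust activated with Cu(OAc)2·H2O and AgNO3, MeOH/H2O, rt
Reagents that add atoms: none
Why: Cis-semireduction by copper- and silver-activated zinc of an alkyne activated by a propargylic hydroxyl delivers both hydrogens syn to give the (Z)-alkene needed for ring B, and it tolerates sulfur, the aldehyde and the terminal vinyl group where a palladium hydrogenation would not.

Step 9
Reactants: 10 (2R,3R,4Z)-6-hydroxy-3-methoxy-2-[2-(trimethylsilyl)-1,3-dithian-2-yl]octa-4,7-dienal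
Product: 11 (2R,3R,4Z)-3-methoxy-6-oxo-2-[2-(trimethylsilyl)-1,3-dithian-2-yl]octa-4,7-dienal
Conditions: activated MnO2 (excess), CH2Cl2, rt
Reagents that add atoms: none
Why: Allylic oxidation with MnO2 should touch only the doubly allylic alcohol, converging both epimers to the cross-conjugated dienone while sparing the aldehyde, the thioacetal and the Z geometry.

Step 10
Reactants: 11 (2R,3R,4Z)-3-methoxy-6-oxo-2-[2-(trimethylsilyl)-1,3-dithian-2-yl]octa-4,7-dienal
Product: 12 (2R,3R,4Z)-3-methoxy-8-nitro-6-oxo-2-[2-(trimethylsilyl)-1,3-dithian-2-yl]oct-4-enal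
Conditions: NaNO2, AcOH, THF, rt
Reagents that add atoms: sodium nitrite, [Na+].[O-]N=O
Why: Conjugate addition of nitrous acid to an enone (Michael-type addition of nitrite) should occur at the unsubstituted vinyl terminus, the less hindered and more electrophilic of the two enone β-carbons, giving the 1-nitro-3-ketone.

Step 11
Reactants: 12 (2R,3R,4Z)-3-methoxy-8-nitro-6-oxo-2-[2-(trimethylsilyl)-1,3-dithian-2-yl]oct-4-enal
Product: 14 (1S,4R,5S,6S,7S)-4-methoxy-7-nitrospiro[bicyclo[3.3.1]non-2-ene-9,2'-[1,3]dithiane]-1,6-diol, via monocyclic ring B alkoxide 13 (not isolated)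
Conditions: Bu4N[Ph3SiF2] (TBAT, 2.5 equiv), THF (0.005 M), −40 °C to rt; AcOH, aq. NH4Cl
Reagents that add atoms: none
Why: Proposed new method: fluoride should first convert the acidic primary nitro group into its ammonium nitronate (which can neither quench a carbanion nor lose nitrite by E1cB elimination) and then attack silicon of the 2-silyl-dithiane, whose dithianyl anion (the masked acyl anion, C9) adds to the ketone C1, after which the nitronate carbon C7 adds to the aldehyde C6 in a nitro-aldol reaction. The closest known reaction types are the fluoride- or Lewis-base-promoted carbonyl addition of 2-trimethylsilyl-1,3-dithianes and the fluoride-mediated intramolecular Henry cyclisation; their union in one flask on one substrate is the new element. Ring B closes by 6-exo-trig attack on the ketone (attack on the aldehyde on the neighbouring carbon would need a three-membered ring, attack on the enone β-carbon a four-membered ring), and ring A closes by 6-(enolexo)-exo-trig attack of the nitronate on the aldehyde once a ring flip has placed both arms 1,3-diaxial on ring B. C1 is set in a chair transition state with the formyl, methoxy and nitroethyl groups equatorial, which puts the nitroethyl arm cis to the formyl group as ring A demands; C5 is retained (and can equilibrate through the aldehyde enolate towards the favoured trans relationship with the C4 methoxy group); C7 should end with the nitro group equatorial under reversible nitronate protonation; C6 is expected mainly as the equatorial alcohol because its axial position is 1,3-diaxial to a dithiane sulfur, which is of no consequence because C6 is reset in steps 13 and 14. The step needs ring B to form before ring A and cyclisation to outrun oligomerisation; the first is secured because an initial nitro-aldol would be an eight-membered closure, the second by high dilution.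

Step 12
Reactants: 14 (1S,4R,5S,6S,7S)-4-methoxy-7-nitrospiro[bicyclo[3.3.1]non-2-ene-9,2'-[1,3]dithiane]-1,6-diol, 15 (2E)-dodec-2-enoic acid
Product: 17 (2E)-N-[(1S,4R,5S,6S,7S)-1,6-dihydroxy-4-methoxyspiro[bicyclo[3.3.1]non-2-ene-9,2'-[1,3]dithian]-7-yl]dodec-2-enamide, via bicyclic amine 16 (not isolated)
Conditions: Zn, AcOH/THF, rt; filter, concentrate; then 15, EDC·HCl, HOBt (cat.), i-Pr2NEt, CH2Cl2, 0 °C to rt
Reagents that add atoms: none
Why: Zinc/acetic acid reduction of the aliphatic nitro group gives the amine with retention at C7, and carbodiimide amide coupling (EDC/HOBt) should acylate nitrogen in preference to the secondary and tertiary hydroxyls.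

Step 13
Reactants: 17 (2E)-N-[(1S,4R,5S,6S,7S)-1,6-dihydroxy-4-methoxyspiro[bicyclo[3.3.1]non-2-ene-9,2'-[1,3]dithian]-7-yl]dodec-2-enamide
Product: 18 (2E)-N-[(1S,4R,5R,7S)-1-hydroxy-4-methoxy-6-oxospiro[bicyclo[3.3.1]non-2-ene-9,2'-[1,3]dithian]-7-yl]dodec-2-enamide
Conditions: (COCl)2, DMSO, CH2Cl2, −78 °C; Et3N, −78 to −20 °C
Reagents that add atoms: none
Why: Swern oxidation converts the only secondary alcohol (C6) into the ketone, the tertiary C1 carbinol cannot react, the dithiane that still masks C9 is inert to activated DMSO, and C7 stays in its favoured equatorial amide configuration.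

Step 14
Reactants: 18 (2E)-N-[(1S,4R,5R,7S)-1-hydroxy-4-methoxy-6-oxospiro[bicyclo[3.3.1]non-2-ene-9,2'-[1,3]dithian]-7-yl]dodec-2-enamide
Product: 19 (2E)-N-[(1S,4R,5S,6R,7S)-1,6-dihydroxy-4-methoxyspiro[bicyclo[3.3.1]non-2-ene-9,2'-[1,3]dithian]-7-yl]dodec-2-enamide
Conditions: LiBH(s-Bu)3 (L-Selectride, excess), THF, −78 °C; aq. NH4Cl
Reagents that add atoms: none
Why: Bulky-hydride reduction of the cyclohexanone, in which the axial face of C6 is blocked by the dithiane sulfur lying 1,3-diaxial over ring A, so hydride should enter equatorially and give the axial C6 alcohol cis to the equatorial amide, as in the target.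

Step 15
Reactants: 19 (2E)-N-[(1S,4R,5S,6R,7S)-1,6-dihydroxy-4-methoxyspiro[bicyclo[3.3.1]non-2-ene-9,2'-[1,3]dithian]-7-yl]dodec-2-enamide
Product: 20 (2E)-N-[(1S,4R,5S,6R,7S)-1,6-dihydroxy-4-methoxy-9-oxobicyclo[3.3.1]non-2-en-7-yl]dodec-2-enamide
Conditions: PhI(OCOCF3)2, MeCN/H2O (9:1), 0 °C to rt
Reagents that add atoms: water, O
Why: Oxidative dethioacetalisation with PhI(OCOCF3)2 should unveil the C9 ketone under mild, non-basic conditions that spare the alkene, the amide and the aldol-type C6 carbinol, whose β-elimination and retro-aldol pathways would in any case need a bridgehead enolate.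

Step 16
Reactants: 20 (2E)-N-[(1S,4R,5S,6R,7S)-1,6-dihydroxy-4-methoxy-9-oxobicyclo[3.3.1]non-2-en-7-yl]dodec-2-enamide
Product: 21 (2E)-N-[(1S,2S,4S,5S,6S,7R,8S)-1,7-dihydroxy-5-methoxy-10-oxo-3-oxatricyclo[4.3.1.0(2,4)]decan-8-yl]dodec-2-enamide (target)
Conditions: VO(acac)2 (5 mol%), t-BuOOH, CH2Cl2, 0 °C to rt
Reagents that add atoms: tert-butyl hydroperoxide, CC(C)(C)OO
Why: Vanadium-catalysed hydroxyl-directed epoxidation is selective for the allylic ring alkene over the electron-poor acrylamide-type alkene, and oxygen should be delivered to the exo face, on which the pseudo-equatorial C1 hydroxyl lies, because the endo face of ring B is the concave one under ring A and is screened by the endo C7–H, a bias expected to outweigh the pseudoaxial C4 methoxy group on the exo face.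

**Compound list**

1 | 1-penten-4-yn-3-ol (racemic) | C=CC(O)C#C | starting material
2 | tert-butyldimethyl(pent-1-en-4-yn-3-yloxy)silane (racemic) | C=CC(O[Si](C)(C)C(C)(C)C)C#C | intermediate
3 | 4-[(tert-butyldimethylsilyl)oxy]hex-5-en-2-ynal (racemic) | O=CC#CC(O[Si](C)(C)C(C)(C)C)C=C | intermediate
4 | 2-(trimethylsilyl)-1,3-dithiane | C[Si](C)(C)C1SCCCS1 | starting material
5 | 2-[2-(trimethylsilyl)-1,3-dithian-2-yl]ethanol | C[Si](C)(C)C1(CCO)SCCCS1 | intermediate
6 | [2-(trimethylsilyl)-1,3-dithian-2-yl]acetaldehyde | C[Si](C)(C)C1(CC=O)SCCCS1 | intermediate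
7 | (2R,3S)-6-[(tert-butyldimethylsilyl)oxy]-3-hydroxy-2-[2-(trimethylsilyl)-1,3-dithian-2-yl]oct-7-en-4-ynal (C6 epimers) | C=CC(O[Si](C)(C)C(C)(C)C)C#C[C@@H](O)[C@H](C=O)C1(SCCCS1)[Si](C)(C)C | intermediate
8 | (2R,3S)-6-[(tert-butyldimethylsilyl)oxy]-3-methoxy-2-[2-(trimethylsilyl)-1,3-dithian-2-yl]oct-7-en-4-ynal (C6 epimers) | C=CC(O[Si](C)(C)C(C)(C)C)C#C[C@@H](OC)[C@H](C=O)C1(SCCCS1)[Si](C)(C)C | intermediate
9 | (2R,3S)-6-hydroxy-3-methoxy-2-[2-(trimethylsilyl)-1,3-dithian-2-yl]oct-7-en-4-ynal (C6 epimers) | C=CC(O)C#C[C@@H](OC)[C@H](C=O)C1(SCCCS1)[Si](C)(C)C | intermediate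
10 | (2R,3R,4Z)-6-hydroxy-3-methoxy-2-[2-(trimethylsilyl)-1,3-dithian-2-yl]octa-4,7-dienal (C6 epimers) | C=CC(O)/C=C\[C@@H](OC)[C@H](C=O)C1(SCCCS1)[Si](C)(C)C | intermediate
11 | (2R,3R,4Z)-3-methoxy-6-oxo-2-[2-(trimethylsilyl)-1,3-dithian-2-yl]octa-4,7-dienal | C=CC(=O)/C=C\[C@@H](OC)[C@H](C=O)C1(SCCCS1)[Si](C)(C)C | intermediate
12 | (2R,3R,4Z)-3-methoxy-8-nitro-6-oxo-2-[2-(trimethylsilyl)-1,3-dithian-2-yl]oct-4-enal | [O-][N+](=O)CCC(=O)/C=C\[C@@H](OC)[C@H](C=O)C1(SCCCS1)[Si](C)(C)C | intermediate
13 | (7R,8R,11S)-11-hydroxy-8-methoxy-11-(2-nitroethyl)-1,5-dithiaspiro[5.5]undec-9-ene-7-carbaldehyde (present as its ammonium alkoxide/nitronate) | [O-][N+](=O)CC[C@@]1(O)C2(SCCCS2)[C@@H](C=O)[C@H](OC)C=C1 | intermediate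
14 | (1S,4R,5S,6S,7S)-4-methoxy-7-nitrospiro[bicyclo[3.3.1]non-2-ene-9,2'-[1,3]dithiane]-1,6-diol | [O-][N+](=O)[C@H]1C[C@@]2(O)C3(SCCCS3)[C@@H]([C@@H]1O)[C@H](OC)C=C2 | intermediate
15 | (2E)-dodec-2-enoic acid | CCCCCCCCC/C=C/C(=O)O | starting material
16 | (1S,4R,5S,6S,7S)-7-amino-4-methoxyspiro[bicyclo[3.3.1]non-2-ene-9,2'-[1,3]dithiane]-1,6-diol | N[C@H]1C[C@@]2(O)C3(SCCCS3)[C@@H]([C@@H]1O)[C@H](OC)C=C2 | intermediate
17 | (2E)-N-[(1S,4R,5S,6S,7S)-1,6-dihydroxy-4-methoxyspiro[bicyclo[3.3.1]non-2-ene-9,2'-[1,3]dithian]-7-yl]dodec-2-enamide | CCCCCCCCC/C=C/C(=O)N[C@H]1C[C@@]2(O)C3(SCCCS3)[C@@H]([C@@H]1O)[C@H](OC)C=C2 | intermediate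
18 | (2E)-N-[(1S,4R,5R,7S)-1-hydroxy-4-methoxy-6-oxospiro[bicyclo[3.3.1]non-2-ene-9,2'-[1,3]dithian]-7-yl]dodec-2-enamide | CCCCCCCCC/C=C/C(=O)N[C@H]1C[C@@]2(O)C3(SCCCS3)[C@@H](C1=O)[C@H](OC)C=C2 | intermediate
19 | (2E)-N-[(1S,4R,5S,6R,7S)-1,6-dihydroxy-4-methoxyspiro[bicyclo[3.3.1]non-2-ene-9,2'-[1,3]dithian]-7-yl]dodec-2-enamide | CCCCCCCCC/C=C/C(=O)N[C@H]1C[C@@]2(O)C3(SCCCS3)[C@@H]([C@H]1O)[C@H](OC)C=C2 | intermediate
20 | (2E)-N-[(1S,4R,5S,6R,7S)-1,6-dihydroxy-4-methoxy-9-oxobicyclo[3.3.1]non-2-en-7-yl]dodec-2-enamide | CCCCCCCCC/C=C/C(=O)N[C@H]1C[C@@]2(O)C(=O)[C@@H]([C@H]1O)[C@H](OC)C=C2 | intermediate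
21 | (2E)-N-[(1S,2S,4S,5S,6S,7R,8S)-1,7-dihydroxy-5-methoxy-10-oxo-3-oxatricyclo[4.3.1.0(2,4)]decan-8-yl]dodec-2-enamide | CCCCCCCCC/C=C/C(=O)N[C@H]1C[C@@]2(O)C(=O)[C@@H]([C@H]1O)[C@H](OC)[C@@H]1O[C@@H]12 | target

**Summary**

Total step count: 16. Longest linear sequence: 14 steps (steps 1, 2 and 5 to 16; the branch through steps 3 and 4 is equally long).

**Steps most likely to fail**

Step 11 (the proposed new method). What may go wrong: loss of nitrite from the 1-nitro-3-ketone by E1cB elimination before the ketone is consumed, protodesilylation of the dithianyl silicate by the acidic nitro C–H before it reaches the ketone, intermolecular carbonyl addition, or arrest after the first ring closure. Fallback, from 12 back to 14: the two bond formations are separated into two known reactions. Lewis-base catalysis with tetrabutylammonium phenoxide in THF (carbonyl addition of a 2-silyl-1,3-dithiane with silyl transfer to the new alkoxide, so that no free alkoxide or fluoride is present) should convert 12 into (7R,8R,11S)-8-methoxy-11-(2-nitroethyl)-11-[(trimethylsilyl)oxy]-1,5-dithiaspiro[5.5]undec-9-ene-7-carbaldehyde F1, which is isolated. An amine-base intramolecular Henry reaction of F1 (DBU, MeCN, high dilution) should then close ring A to give (1S,4R,5S,6S,7S)-4-methoxy-7-nitro-1-[(trimethylsilyl)oxy]spiro[bicyclo[3.3.1]non-2-ene-9,2'-[1,3]dithian]-6-ol F2. Mild aqueous acid (dilute HCl, THF) removes the silyl ether of F2 to give 14.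

Step 5. What may go wrong: sluggish enamine formation from the hindered donor, erosion of facial selectivity, or self-condensation of the ynal. Fallback, from 3 and 6 back to 7: the aldol is run without asymmetric induction (DL-proline, DMF) to give racemic anti-6-[(tert-butyldimethylsilyl)oxy]-3-hydroxy-2-[2-(trimethylsilyl)-1,3-dithian-2-yl]oct-7-en-4-ynal F3. F3 is resolved by a lipase (Candida antarctica lipase B, vinyl acetate, t-BuOMe), which should acylate the propargylic carbinol of the (3S) series to give (2R,3S)-6-[(tert-butyldimethylsilyl)oxy]-1-oxo-2-[2-(trimethylsilyl)-1,3-dithian-2-yl]oct-7-en-4-yn-3-yl acetate F4, separable from the unreacted (3R) alcohol. Lipase-catalysed hydrolysis of F4 in phosphate buffer (pH 7) should return enantioenriched 7.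

Step 10. What may go wrong: nitrosation at sulfur with loss of the thioacetal, or Z-to-E isomerisation of the enone under nitrous acid. Fallback, from 11 back to 12: conjugate hydroiodination of the vinyl ketone (NaI, TMSCl, wet MeCN, 0 °C) should give (2R,3R,4Z)-8-iodo-3-methoxy-6-oxo-2-[2-(trimethylsilyl)-1,3-dithian-2-yl]oct-4-enal F5. Kornblum substitution of F5 (NaNO2, phloroglucinol, DMSO) should then install the nitro group under neutral, non-nitrosating conditions to give 12.

Further compounds
F1 | step 11 | (7R,8R,11S)-8-methoxy-11-(2-nitroethyl)-11-[(trimethylsilyl)oxy]-1,5-dithiaspiro[5.5]undec-9-ene-7-carbaldehyde | [O-][N+](=O)CC[C@@]1(O[Si](C)(C)C)C2(SCCCS2)[C@@H](C=O)[C@H](OC)C=C1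
F2 | step 11 | (1S,4R,5S,6S,7S)-4-methoxy-7-nitro-1-[(trimethylsilyl)oxy]spiro[bicyclo[3.3.1]non-2-ene-9,2'-[1,3]dithian]-6-ol | [O-][N+](=O)[C@H]1C[C@@]2(O[Si](C)(C)C)C3(SCCCS3)[C@@H]([C@@H]1O)[C@H](OC)C=C2
F3 | step 5 | racemic anti-6-[(tert-butyldimethylsilyl)oxy]-3-hydroxy-2-[2-(trimethylsilyl)-1,3-dithian-2-yl]oct-7-en-4-ynal | C=CC(O[Si](C)(C)C(C)(C)C)C#CC(O)C(C=O)C1(SCCCS1)[Si](C)(C)C
F4 | step 5 | (2R,3S)-6-[(tert-butyldimethylsilyl)oxy]-1-oxo-2-[2-(trimethylsilyl)-1,3-dithian-2-yl]oct-7-en-4-yn-3-yl acetate | C=CC(O[Si](C)(C)C(C)(C)C)C#C[C@@H](OC(C)=O)[C@H](C=O)C1(SCCCS1)[Si](C)(C)C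
F5 | step 10 | (2R,3R,4Z)-8-iodo-3-methoxy-6-oxo-2-[2-(trimethylsilyl)-1,3-dithian-2-yl]oct-4-enal | ICCC(=O)/C=C\[C@@H](OC)[C@H](C=O)C1(SCCCS1)[Si](C)(C)C
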